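**Retrosynthetic overview**
- Last bond made is C12–C13. C12 is the former lactone carbonyl carbon, used as a primary tosylate. C13 is the β-carbon of the C15-oxygenated butenyl unit. Both are natively electrophilic, so C13 is inverted to a (Z)-γ-silyloxyvinylzinc (a β-acylvinyl-anion, homoenolate-type d3 reagent) that already carries the 13Z geometry.
- The electrophile is the finished ring A/ring B diacetate. The 6β,7α-diacetate comes from a 6,8-diene by one-pot iodo-acetoxylation and acetoxonium opening.
- The diene comes from a C7 ketone (allylic oxidation of the 8(9)-ene), by reduction and dehydration.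
- No ring is formed. Rings A and B, with C5 and C10, are taken intact from (+)-sclareolide, whose lactone is opened; the d3 reagent comes from 2-butyn-1-ol.

Assumption: labdane numbering is used throughout, α is the face opposite the C10 methyl group, and (+)-sclareolide, 2-butyn-1-ol and all reagents are taken as commercial.

**Step 1**
Reactants: 1 (+)-sclareolide
Product: 2 methyl 13,14,15,16-tetranorlabd-8-en-12-oate
Conditions: conc. H2SO4, MeOH, rt, 72 h
Reagents that add atoms: methanol, CO
Why: Acid-catalysed lactone methanolysis with E1 loss of the tertiary C8 oxygen (Fischer esterification/dehydration) under equilibrating conditions gives the tetrasubstituted 8(9)-alkene as the thermodynamic isomer (minor 7-ene and exocyclic isomers are removed on AgNO3-impregnated silica); C5 and C10 are untouched.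

**Step 2**
Reactants: 2 methyl 13,14,15,16-tetranorlabd-8-en-12-oate
Product: 3 methyl 7-oxo-13,14,15,16-tetranorlabd-8-en-12-oate
Conditions: CrO3, 3,5-dimethylpyrazole, CH2Cl2, −20 °C
Reagents that add atoms: chromium trioxide, O=[Cr](=O)=O
Why: Allylic oxidation with the CrO3–3,5-dimethylpyrazole complex converts the only ring methylene next to the tetrasubstituted alkene (C7) into the conjugated enone, because C11 is deactivated by the ester and shielded by the C10 quaternary centre.

**Step 3**
Reactants: 3 methyl 7-oxo-13,14,15,16-tetranorlabd-8-en-12-oate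
Product: 4 13,14,15,16-tetranorlabd-8-ene-7β,12-diol
Conditions: iBu2AlH (5 equiv), CH2Cl2, −78 → 0 °C; aqueous potassium sodium tartrate
Reagents that add atoms: none
Why: Hydride reduction takes the ester to the primary alcohol and the enone to the allylic alcohol in 1,2-fashion; hydride enters C7 from the open α face (7β-OH major), and this centre is removed again in step 5, so its configuration does not matter.

**Step 4**
Reactants: 4 13,14,15,16-tetranorlabd-8-ene-7β,12-diol
Product: 5 7β-hydroxy-13,14,15,16-tetranorlabd-8-en-12-yl 4-methylbenzenesulfonate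
Conditions: TsCl (1.15 equiv), pyridine, CH2Cl2, 0 °C
Reagents that add atoms: 4-methylbenzenesulfonyl chloride, Cc1ccc(cc1)S(Cl)(=O)=O
Why: Chemoselective sulfonylation, since the unhindered primary alcohol reacts far faster than the hindered secondary allylic C7 alcohol; this installs the leaving group for the final cross-coupling.

**Step 5**
Reactants: 5 7β-hydroxy-13,14,15,16-tetranorlabd-8-en-12-yl 4-methylbenzenesulfonate
Product: 7 13,14,15,16-tetranorlabda-6,8-dien-12-yl 4-methylbenzenesulfonate, via sulfamate ester 6 (not isolated)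
Conditions: methyl N-(triethylammoniosulfonyl)carbamate (Burgess reagent, 2 equiv), benzene, rt → 60 °C
Reagents that add atoms: none
Why: Burgess dehydration, in which the C7 sulfamate leaves as a tight allyl-cation ion pair and its own anion removes the neighbouring cis H6β (syn elimination) to give the homoannular 6,8-diene; the primary tosylate is inert under these neutral conditions.

**Step 6**
Reactants: 7 13,14,15,16-tetranorlabda-6,8-dien-12-yl 4-methylbenzenesulfonate
Product: 10 6β,7α-diacetoxy-13,14,15,16-tetranorlabd-8-en-12-yl 4-methylbenzenesulfonate, via iodoacetate 8 (not isolated), via acetoxonium acetate 9 (not isolated)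
Conditions: I2 (1.05 equiv), AgOAc (2.5 equiv), dry AcOH/benzene, rt, dark; then 50 °C
Reagents that add atoms: silver acetate, CC(=O)[O-].[Ag+]
Why: Prévost trans-diacetoxylation: acetyl hypoiodite puts iodine on C6 from the open α face and acetate adds anti at C7; the 7β-acetate then displaces silver-activated iodide to form a β-face acetoxonium ion, which acetate opens at allylic C7 from the α face (trans-diaxial opening), giving the 6β,7α-diacetate (6S,7S).

**Step 7**
Reactants: 11 2-butyn-1-ol
Product: 13 (Z)-3-iodobut-2-en-1-ol, via cyclic vinylalanate 12 (not isolated)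
Conditions: NaAlH2(OCH2CH2OCH3)2 (1.6 equiv), THF, 0 °C → rt; then I2, THF, −78 → 0 °C
Reagents that add atoms: iodine, II
Why: Alkoxide-directed trans-hydroalumination of the propargylic alcohol places aluminium on C3 cis to the CH2O group (five-membered alanate), and iodinolysis with retention gives only the Z vinyl iodide, which fixes the later 13Z geometry.

**Step 8**
Reactants: 13 (Z)-3-iodobut-2-en-1-ol
Product: 14 (Z)-tert-butyl[(3-iodobut-2-en-1-yl)oxy]dimethylsilane
Conditions: TBSCl, imidazole, CH2Cl2, rt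
Reagents that add atoms: tert-butyldimethylsilyl chloride, CC(C)(C)[Si](C)(C)Cl
Why: Standard silylation of the primary alcohol makes the C15 oxygen compatible with the organolithium and organozinc chemistry and allows acetate-sparing removal at the end.

**Step 9**
Reactants: 10 6β,7α-diacetoxy-13,14,15,16-tetranorlabd-8-en-12-yl 4-methylbenzenesulfonate; 14 (Z)-tert-butyl[(3-iodobut-2-en-1-yl)oxy]dimethylsilane
Product: 18 (13Z)-6β,7α-diacetoxylabda-8,13-dien-15-ol, via vinyllithium 15 (not isolated), via vinylzinc chloride 16 (not isolated), via silyl ether 17 (not isolated)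
Conditions: 14 (1.8 equiv), tBuLi (2.0 equiv per 14), Et2O, −78 °C; ZnCl2, THF, −78 → 0 °C; then 10, Pd2(dba)3 (2 mol %), PCyp3 (8 mol %), N-methylimidazole, THF/NMP, 80 °C; aqueous work-up, crude 17 in THF, HF·pyridine, pyridine, 0 °C → rt
Reagents that add atoms: none
Why: Negishi alkyl–alkenyl cross-coupling with the vinyl partner as nucleophile: iodine–lithium exchange and transmetalation to zinc proceed with retention to give a (Z)-γ-silyloxyvinylzinc, a β-acylvinyl-anion (homoenolate-type d3) equivalent, so its natively electrophilic β-carbon C13 is joined to the electrophilic C12 tosylate by a zerovalent palladium/PCyp3 catalyst that adds oxidatively in SN2 fashion and outruns β-hydride elimination; the Z-alkene is transferred unchanged and HF·pyridine then frees the C15 alcohol without touching the acetates.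

**Compound list**
1 | (+)-sclareolide, (3aR,5aS,9aS,9bR)-3a,6,6,9a-tetramethyldecahydronaphtho[2,1-b]furan-2(1H)-one (8α,12-olide; 5α-H, 9α-H, 10β-CH3) | C1C[C@@]3(C)OC(=O)C[C@@H]3[C@@]2(C)CCCC(C)(C)[C@H]12 | starting material
2 | methyl 13,14,15,16-tetranorlabd-8-en-12-oate (5S,10S; tetrasubstituted C8=C9) | C1CC(C)=C(CC(=O)OC)[C@@]2(C)CCCC(C)(C)[C@H]12 | intermediate
3 | methyl 7-oxo-13,14,15,16-tetranorlabd-8-en-12-oate | C1C(=O)C(C)=C(CC(=O)OC)[C@@]2(C)CCCC(C)(C)[C@H]12 | intermediate
4 | 13,14,15,16-tetranorlabd-8-ene-7β,12-diol | C1[C@H](O)C(C)=C(CCO)[C@@]2(C)CCCC(C)(C)[C@H]12 | intermediate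
5 | 7β-hydroxy-13,14,15,16-tetranorlabd-8-en-12-yl 4-methylbenzenesulfonate | C1[C@H](O)C(C)=C(CCOS(=O)(=O)c3ccc(C)cc3)[C@@]2(C)CCCC(C)(C)[C@H]12 | intermediate
6 | triethylammonium salt of the 7β-O-[N-(methoxycarbonyl)sulfamate] of 5 | C1[C@H](OS(=O)(=O)[N-]C(=O)OC)C(C)=C(CCOS(=O)(=O)c3ccc(C)cc3)[C@@]2(C)CCCC(C)(C)[C@H]12.CC[NH+](CC)CC | intermediate
7 | 13,14,15,16-tetranorlabda-6,8-dien-12-yl 4-methylbenzenesulfonate | C1=CC(C)=C(CCOS(=O)(=O)c3ccc(C)cc3)[C@@]2(C)CCCC(C)(C)[C@H]12 | intermediate
8 | 7β-acetoxy-6α-iodo-13,14,15,16-tetranorlabd-8-en-12-yl 4-methylbenzenesulfonate | I[C@H]1[C@H](OC(C)=O)C(C)=C(CCOS(=O)(=O)c3ccc(C)cc3)[C@@]2(C)CCCC(C)(C)[C@H]12 | intermediate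
9 | 6β,7β-bridged 2-methyl-1,3-dioxolan-2-ylium (acetoxonium) acetate of the 8-en-12-yl tosylate | CC3=[O+][C@@H]1[C@H](O3)C(C)=C(CCOS(=O)(=O)c4ccc(C)cc4)[C@@]2(C)CCCC(C)(C)[C@H]12.CC(=O)[O-] | intermediate
10 | 6β,7α-diacetoxy-13,14,15,16-tetranorlabd-8-en-12-yl 4-methylbenzenesulfonate (5S,6S,7S,10S) | CC(=O)O[C@@H]1[C@@H](OC(C)=O)C(C)=C(CCOS(=O)(=O)c3ccc(C)cc3)[C@@]2(C)CCCC(C)(C)[C@H]12 | intermediate
11 | 2-butyn-1-ol | CC#CCO | starting material
12 | sodium 2,2-bis(2-methoxyethoxy)-3-methyl-2,5-dihydro-1,2-oxaluminol-2-uide (cyclic vinylalanate) | CC1=CCO[Al-]1(OCCOC)OCCOC.[Na+] | intermediate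
13 | (Z)-3-iodobut-2-en-1-ol | C/C(I)=C/CO | intermediate
14 | (Z)-tert-butyl[(3-iodobut-2-en-1-yl)oxy]dimethylsilane | C/C(I)=C/CO[Si](C)(C)C(C)(C)C | intermediate
15 | (E)-4-(tert-butyldimethylsilyloxy)but-2-en-2-yllithium | C/C([Li])=C/CO[Si](C)(C)C(C)(C)C | intermediate
16 | (Z)-4-(tert-butyldimethylsilyloxy)but-2-en-2-ylzinc chloride | C/C([Zn]Cl)=C/CO[Si](C)(C)C(C)(C)C | intermediate
17 | (13Z)-6β,7α-diacetoxy-15-(tert-butyldimethylsilyloxy)labda-8,13-diene | CC(=O)O[C@@H]1[C@@H](OC(C)=O)C(C)=C(CC/C(C)=C\CO[Si](C)(C)C(C)(C)C)[C@@]2(C)CCCC(C)(C)[C@H]12 | intermediate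
18 | (13Z)-6β,7α-diacetoxylabda-8,13-dien-15-ol (5S,6S,7S,10S), CNP0187815.3 | CC(=O)O[C@@H]1[C@@H](OC(C)=O)C(C)=C(CC/C(C)=C\CO)[C@@]2(C)CCCC(C)(C)[C@H]12 | target

**Totals and risks**
Total step count: 9. Longest linear sequence: 7 (steps 1–6 and 9).

Steps most likely to fail:

Step 9, the key coupling. The risks are β-hydride elimination from the alkylpalladium, ionisation of the hindered allylic C7 acetate by zerovalent palladium, and 1,4-silyl migration in 15 before zinc transmetalation. The fallback sets out from 10 and comes back to the route at 17. It exchanges the roles of the two partners: NaI in acetone turns 10 into the iodide 6β,7α-diacetoxy-12-iodo-13,14,15,16-tetranorlabd-8-ene F6; zinc insertion (Zn dust, LiCl, THF, 40 °C) gives (6β,7α-diacetoxy-13,14,15,16-tetranorlabd-8-en-12-yl)zinc iodide F7; this is coupled with the vinyl iodide 14 under Pd(PPh3)4 at rt to give 17, which is desilylated with HF·pyridine as in step 9.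

Step 6, the one-pot trans-diacetoxylation. The risks are iodine attack at the tetrasubstituted end of the diene, 1,4-addition, and opening of the acetoxonium ion at C6. The fallback sets out from 7 and comes back at 10, and separates the events. NBS in aqueous THF gives the bromohydrin 6α-bromo-7β-hydroxy-13,14,15,16-tetranorlabd-8-en-12-yl tosylate F3. NaH in THF at 0 °C closes it to the isolated β-epoxide 6β,7β-epoxy-13,14,15,16-tetranorlabd-8-en-12-yl tosylate F4. Acetic acid opens this vinyl epoxide at allylic C7 with inversion to 7α-acetoxy-6β-hydroxy-13,14,15,16-tetranorlabd-8-en-12-yl tosylate F5. Ac2O, DMAP and Et3N then acetylate the axial 6β-alcohol to give 10.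

Step 5, the dehydration. The risk is proton loss from C11 to give the 7,9(11)-diene instead of the 6,8-diene. The fallback sets out from 5 and comes back at 7, and fixes the new double bond by enolate regiochemistry instead of by an elimination. MnO2 oxidises 5 to the enone 7-oxo-13,14,15,16-tetranorlabd-8-en-12-yl tosylate F1. Kinetic deprotonation at C6 (KN(SiMe3)2, THF, −78 °C) and trapping with PhNTf2 gives the dienyl triflate 7-(trifluoromethylsulfonyloxy)-13,14,15,16-tetranorlabda-6,8-dien-12-yl tosylate F2. Hydrogenolysis with Pd(PPh3)4, LiCl and Bu3SnH in THF at rt gives 7.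

**Further compounds**
F1 | step 5 | 7-oxo-13,14,15,16-tetranorlabd-8-en-12-yl 4-methylbenzenesulfonate | C1C(=O)C(C)=C(CCOS(=O)(=O)c3ccc(C)cc3)[C@@]2(C)CCCC(C)(C)[C@H]12
F2 | step 5 | 7-(trifluoromethylsulfonyloxy)-13,14,15,16-tetranorlabda-6,8-dien-12-yl 4-methylbenzenesulfonate | C1=C(OS(=O)(=O)C(F)(F)F)C(C)=C(CCOS(=O)(=O)c3ccc(C)cc3)[C@@]2(C)CCCC(C)(C)[C@H]12
F3 | step 6 | 6α-bromo-7β-hydroxy-13,14,15,16-tetranorlabd-8-en-12-yl 4-methylbenzenesulfonate | Br[C@H]1[C@H](O)C(C)=C(CCOS(=O)(=O)c3ccc(C)cc3)[C@@]2(C)CCCC(C)(C)[C@H]12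
F4 | step 6 | 6β,7β-epoxy-13,14,15,16-tetranorlabd-8-en-12-yl 4-methylbenzenesulfonate | O3[C@@H]1[C@H]3C(C)=C(CCOS(=O)(=O)c4ccc(C)cc4)[C@@]2(C)CCCC(C)(C)[C@H]12
F5 | step 6 | 7α-acetoxy-6β-hydroxy-13,14,15,16-tetranorlabd-8-en-12-yl 4-methylbenzenesulfonate | O[C@@H]1[C@@H](OC(C)=O)C(C)=C(CCOS(=O)(=O)c3ccc(C)cc3)[C@@]2(C)CCCC(C)(C)[C@H]12
F6 | step 9 | 6β,7α-diacetoxy-12-iodo-13,14,15,16-tetranorlabd-8-ene | CC(=O)O[C@@H]1[C@@H](OC(C)=O)C(C)=C(CCI)[C@@]2(C)CCCC(C)(C)[C@H]12
F7 | step 9 | (6β,7α-diacetoxy-13,14,15,16-tetranorlabd-8-en-12-yl)zinc iodide | CC(=O)O[C@@H]1[C@@H](OC(C)=O)C(C)=C(CC[Zn]I)[C@@]2(C)CCCC(C)(C)[C@H]12
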